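**Retrosynthetic overview**
1. Hansfordiol B ⇒ its bis(methyl ether). The two phenols are unmasked last with BBr3.
2. Methyl ketone ⇒ tert-butyl β-keto ester (loss of isobutene and CO2) ⇒ key crossed Claisen condensation of methyl 16-(3,5-dimethoxyphenyl)hexadecanoate with the lithium enolate of tert-butyl acetate. This forms the C(=O)–CH3 carbon-carbon bond.
3. C16 aryl ester ⇒ hydrogenation of a Wittig alkene ⇒ 3,5-dimethoxybenzaldehyde plus a C15 ω-(methoxycarbonyl)alkyl phosphonium salt.
4. Phosphonium salt ⇒ methyl 15-bromopentadecanoate ⇒ methyl 15-hydroxypentadecanoate ⇒ ω-pentadecalactone.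
5. Rings: none is formed. The benzene ring is bought with the aldehyde, and the macrolactone ring of the starting material is opened in the first step.

Assumption: the SMILES holds no stereocentre (fifteen CH2 groups between ring and carbonyl), so the target is achiral and no enantiocontrol is needed; the only stereo-element on the way is an alkene geometry that is erased by hydrogenation.

**Step 1**
Reactants: 1 ω-pentadecalactone (oxacyclohexadecan-2-one, achiral)
Product: 2 methyl 15-hydroxypentadecanoate
Conditions: MeOH, H2SO4 (cat.), reflux, 16 h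
Reagents that add atoms: methanol, CO
Why: Acid-catalysed transesterification (methanolysis) of the unstrained macrolactone is driven to completion by methanol as solvent and frees the terminal primary alcohol; no stereocentre is involved.

**Step 2**
Reactants: 2 methyl 15-hydroxypentadecanoate
Product: 3 methyl 15-bromopentadecanoate
Conditions: CBr4 (1.2 equiv), PPh3 (1.25 equiv), CH2Cl2, 0 °C to rt
Reagents that add atoms: carbon tetrabromide, BrC(Br)(Br)Br
Why: Appel reaction, in which the primary alcohol is activated as an alkoxyphosphonium ion and displaced by bromide (SN2) under neutral conditions that leave the methyl ester untouched.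

**Step 3**
Reactants: 3 methyl 15-bromopentadecanoate
Product: 4 (15-methoxy-15-oxopentadecyl)triphenylphosphonium bromide
Conditions: PPh3 (1.2 equiv), MeCN, reflux, 48 h; trituration with Et2O, drying in vacuo
Reagents that add atoms: triphenylphosphine, c1ccc(cc1)P(c1ccccc1)c1ccccc1
Why: SN2 quaternisation of triphenylphosphine by an unhindered primary bromide is clean in a polar solvent, and the salt is freed of excess phosphine by trituration.

**Step 4**
Reactants: 4 (15-methoxy-15-oxopentadecyl)triphenylphosphonium bromide (1.15 equiv); 5 3,5-dimethoxybenzaldehyde (1.0 equiv)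
Product: 7 methyl (Z)-16-(3,5-dimethoxyphenyl)hexadec-15-enoate, via phosphonium ylide 6 (not isolated)
Conditions: NaN(SiMe3)2 (1.1 equiv), THF, 0 °C, 30 min; then 5, −78 °C to rt
Reagents that add atoms: none
Why: Wittig olefination, in which the non-stabilised ylide is made with less base than salt so the remote ester is not touched, and it adds to the non-enolisable aromatic aldehyde to give mainly the Z alkene, whose geometry does not matter because step 5 erases it.

**Step 5**
Reactants: 7 methyl (Z)-16-(3,5-dimethoxyphenyl)hexadec-15-enoate (with its minor E isomer)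
Product: 8 methyl 16-(3,5-dimethoxyphenyl)hexadecanoate
Conditions: H2 (1 atm), 10% Pd/C, EtOAc, rt
Reagents that add atoms: none
Why: Heterogeneous catalytic hydrogenation saturates the styrene-type double bond of both isomers while the ester and aryl methyl ethers are inert, and no stereocentre arises.

**Step 6 (key step)**
Reactants: 8 methyl 16-(3,5-dimethoxyphenyl)hexadecanoate; 9 tert-butyl acetate (3.6 equiv)
Product: 12 tert-butyl 18-(3,5-dimethoxyphenyl)-3-oxooctadecanoate, via lithium enolate of tert-butyl acetate 10 (not isolated), via lithium enolate of the keto ester 11 (not isolated)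
Conditions: 9, LiN(iPr)2 (3.5 equiv), THF, −78 °C, 45 min; then 8 in THF, −78 to 0 °C, 3 h; cold 1 M HCl quench
Reagents that add atoms: none
Why: Crossed Claisen condensation, in which the pre-formed enolate 10 (resistant to self-condensation and stable up to 0 °C) attacks the unhindered methyl ester, methoxide leaves, and excess enolate at once deprotonates the product to chelated enolate 11, which makes the union irreversible and blocks a second addition; no stereocentre is formed.

**Step 7**
Reactants: 12 tert-butyl 18-(3,5-dimethoxyphenyl)-3-oxooctadecanoate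
Product: 14 17-(3,5-dimethoxyphenyl)heptadecan-2-one, via free beta-keto acid 13 (not isolated)
Conditions: p-TsOH·H2O (10 mol %), toluene, reflux, N2 sweep, 2 h
Reagents that add atoms: none
Why: Acid-catalysed E1 loss of isobutene from the tert-butyl ester gives the β-keto acid, which decarboxylates at once through a six-membered transition state at 110 °C, while the gas sweep removes isobutene before it can alkylate the electron-rich ring.

**Step 8**
Reactants: 14 17-(3,5-dimethoxyphenyl)heptadecan-2-one
Product: 16 hansfordiol B [17-(3,5-dihydroxyphenyl)heptadecan-2-one], via bis(dibromoboryl) aryl ether 15 (not isolated)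
Conditions: BBr3 (5 equiv, 1 M in CH2Cl2), CH2Cl2, −78 °C to rt, 12 h; then H2O, 0 °C
Reagents that add atoms: none
Why: Lewis-acid aryl methyl ether cleavage, in which BBr3 binds each ether oxygen and bromide removes the methyl group by SN2 to leave aryl borate 15 that water hydrolyses, with the extra equivalents covering reagent bound reversibly by the ketone, which returns unchanged on hydrolysis.

**Compound list**
```
1 | ω-pentadecalactone (oxacyclohexadecan-2-one), achiral | O=C1CCCCCCCCCCCCCCO1 | starting material
2 | methyl 15-hydroxypentadecanoate | COC(=O)CCCCCCCCCCCCCCO | intermediate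
3 | methyl 15-bromopentadecanoate | COC(=O)CCCCCCCCCCCCCCBr | intermediate
4 | (15-methoxy-15-oxopentadecyl)triphenylphosphonium bromide | [Br-].COC(=O)CCCCCCCCCCCCCC[P+](c1ccccc1)(c1ccccc1)c1ccccc1 | intermediate
5 | 3,5-dimethoxybenzaldehyde | COc1cc(C=O)cc(OC)c1 | starting material
6 | methyl 15-(triphenyl-λ5-phosphanylidene)pentadecanoate (ylide, not isolated) | COC(=O)CCCCCCCCCCCCCC=P(c1ccccc1)(c1ccccc1)c1ccccc1 | intermediate
7 | methyl (Z)-16-(3,5-dimethoxyphenyl)hexadec-15-enoate (major isomer; minor E isomer carried along) | COC(=O)CCCCCCCCCCCCC/C=C\c1cc(OC)cc(OC)c1 | intermediate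
8 | methyl 16-(3,5-dimethoxyphenyl)hexadecanoate | COC(=O)CCCCCCCCCCCCCCCc1cc(OC)cc(OC)c1 | intermediate
9 | tert-butyl acetate | CC(=O)OC(C)(C)C | starting material
10 | lithium enolate of tert-butyl acetate (not isolated) | [Li+].C=C([O-])OC(C)(C)C | intermediate
11 | lithium (Z)-enolate (chelate) of tert-butyl 18-(3,5-dimethoxyphenyl)-3-oxooctadecanoate (not isolated) | [Li+].COc1cc(CCCCCCCCCCCCCCC/C([O-])=C/C(=O)OC(C)(C)C)cc(OC)c1 | intermediate
12 | tert-butyl 18-(3,5-dimethoxyphenyl)-3-oxooctadecanoate | CC(C)(C)OC(=O)CC(=O)CCCCCCCCCCCCCCCc1cc(OC)cc(OC)c1 | intermediate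
13 | 18-(3,5-dimethoxyphenyl)-3-oxooctadecanoic acid (not isolated) | OC(=O)CC(=O)CCCCCCCCCCCCCCCc1cc(OC)cc(OC)c1 | intermediate
14 | 17-(3,5-dimethoxyphenyl)heptadecan-2-one | CC(=O)CCCCCCCCCCCCCCCc1cc(OC)cc(OC)c1 | intermediate
15 | 17-[3,5-bis(dibromoboryloxy)phenyl]heptadecan-2-one (not isolated) | CC(=O)CCCCCCCCCCCCCCCc1cc(OB(Br)Br)cc(OB(Br)Br)c1 | intermediate
16 | hansfordiol B, 17-(3,5-dihydroxyphenyl)heptadecan-2-one, achiral | CC(=O)CCCCCCCCCCCCCCCc1cc(O)cc(O)c1 | target
```

**Total step count:** 8. **Longest linear sequence:** 8 steps (1 → 16).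

**Three steps most likely to fail**

Step 6 (crossed Claisen condensation). Ester 8 is enolisable and poorly soluble in the cold. Proton transfer from 8 to enolate 10 can therefore stall the conversion or lead to self-condensation of 8. The fallback replaces the strong-base enolate by a decarboxylative Claisen condensation under nearly neutral conditions. It sets out from 8, which is saponified (LiOH, THF/MeOH/H2O) to 16-(3,5-dimethoxyphenyl)hexadecanoic acid F3. The acid is activated with 1,1'-carbonyldiimidazole in THF to 16-(3,5-dimethoxyphenyl)-1-(1H-imidazol-1-yl)hexadecan-1-one F4. F4 is added to the magnesium enolate made from tert-butyl hydrogen malonate, MgCl2 and Et3N in MeCN. C-acylation and loss of CO2 bring the fallback back to the route at 12.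

Step 4 (Wittig olefination). The waxy, hygroscopic salt 4 can give a partly quenched ylide, and any surplus base attacks the ester. The fallback reverses the polarity of the olefination. It sets out from 2, which is oxidised (Dess–Martin periodinane, CH2Cl2) to methyl 15-oxopentadecanoate F1. F1 is condensed in a Horner–Wadsworth–Emmons reaction with the anion of commercial diethyl (3,5-dimethoxybenzyl)phosphonate (NaH, THF, 0 °C to rt). This gives methyl (E)-16-(3,5-dimethoxyphenyl)hexadec-15-enoate F2. Hydrogenation as in step 5 brings the fallback back to the route at 8.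

Step 8 (BBr3 demethylation). The ketone binds the Lewis acid and may enolise and condense, and the second ether may cleave incompletely. The fallback changes the protecting groups so that no Lewis or Brønsted acid is needed.
- It sets out from 4, whose ylide 6 is combined with commercial 3,5-bis(benzyloxy)benzaldehyde to give methyl (Z)-16-[3,5-bis(benzyloxy)phenyl]hexadec-15-enoate F5.
- LiOH gives (Z)-16-[3,5-bis(benzyloxy)phenyl]hexadec-15-enoic acid F6.
- 1,1'-Carbonyldiimidazole gives (Z)-16-[3,5-bis(benzyloxy)phenyl]-1-(1H-imidazol-1-yl)hexadec-15-en-1-one F7.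
- The magnesium enolate of benzyl hydrogen malonate (MgCl2, Et3N) gives benzyl (Z)-18-[3,5-bis(benzyloxy)phenyl]-3-oxooctadec-17-enoate F8.
- One hydrogenation (H2, 10% Pd/C, EtOAc/EtOH) saturates the alkene and removes all three benzyl groups, giving 18-(3,5-dihydroxyphenyl)-3-oxooctadecanoic acid F9.
- F9 loses CO2 on warming to 45 °C, and the fallback comes back to the route at 16.

**Further compounds**
```
F1 | step 4 | methyl 15-oxopentadecanoate | COC(=O)CCCCCCCCCCCCCC=O
F2 | step 4 | methyl (E)-16-(3,5-dimethoxyphenyl)hexadec-15-enoate | COC(=O)CCCCCCCCCCCCC/C=C/c1cc(OC)cc(OC)c1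
F3 | step 6 | 16-(3,5-dimethoxyphenyl)hexadecanoic acid | OC(=O)CCCCCCCCCCCCCCCc1cc(OC)cc(OC)c1
F4 | step 6 | 16-(3,5-dimethoxyphenyl)-1-(1H-imidazol-1-yl)hexadecan-1-one | O=C(CCCCCCCCCCCCCCCc1cc(OC)cc(OC)c1)n1ccnc1
F5 | step 8 | methyl (Z)-16-[3,5-bis(benzyloxy)phenyl]hexadec-15-enoate | COC(=O)CCCCCCCCCCCCC/C=C\c1cc(OCc2ccccc2)cc(OCc2ccccc2)c1
F6 | step 8 | (Z)-16-[3,5-bis(benzyloxy)phenyl]hexadec-15-enoic acid | OC(=O)CCCCCCCCCCCCC/C=C\c1cc(OCc2ccccc2)cc(OCc2ccccc2)c1
F7 | step 8 | (Z)-16-[3,5-bis(benzyloxy)phenyl]-1-(1H-imidazol-1-yl)hexadec-15-en-1-one | O=C(CCCCCCCCCCCCC/C=C\c1cc(OCc2ccccc2)cc(OCc2ccccc2)c1)n1ccnc1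
F8 | step 8 | benzyl (Z)-18-[3,5-bis(benzyloxy)phenyl]-3-oxooctadec-17-enoate | O=C(CC(=O)CCCCCCCCCCCCC/C=C\c1cc(OCc2ccccc2)cc(OCc2ccccc2)c1)OCc1ccccc1
F9 | step 8 | 18-(3,5-dihydroxyphenyl)-3-oxooctadecanoic acid | OC(=O)CC(=O)CCCCCCCCCCCCCCCc1cc(O)cc(O)c1
```
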